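**Plan**
- The target is read as the (3R)-3-hydroxy-2,2-dimethylchroman bearing a 5-(E)-styryl, a 7-hydroxy and an 8-prenyl group, with C3 as the only stereocentre.
- Retrosynthesis: C3–OH back to the C3 ketone; then the C4–C4a bond together with the C3 oxygen back to an aryl 1,1-dimethylpropargyl ether (O1–C2Me2–C≡CH); then O1–C2; then the styryl C=C (Horner–Wadsworth–Emmons) and the C8–prenyl bond (directed ortho-metalation).
- Enabling feature: the C3 carbinol makes C4 the alpha-carbon of a latent C3 ketone, so O1–C2–C3–C4 is a masked propargyl ether whose oxidised terminal carbon is a carbene. C4a is ortho to O1 and para to the C7 oxygen, C8 (the other ortho carbon) is blocked by prenyl, and the 4-prenyl-3,5-dioxygenated ring is symmetric before etherification.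
- Forward: benzaldehyde → prenyl group between the two oxygens → stilbene → mono-propargyl ether → gold-catalysed oxidation and arylation closes the pyran ring (the only ring formed) as the chroman-3-one → reduction → deprotection.
- Stereochemistry: C3 (R) from catalyst-controlled Corey–Bakshi–Shibata reduction of the C3 ketone; the (E)-alkene from the Horner–Wadsworth–Emmons reaction.

Key step: step 8

**Route**

Step 1
Reactants: 1 3,5-dihydroxybenzaldehyde
Product: 2 3,5-bis(methoxymethoxy)benzaldehyde
Conditions: MOMCl (2.6 equiv), i-Pr2NEt (3 equiv), CH2Cl2/DMF, 0 °C → rt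
Reagents that add atoms: chloromethyl methyl ether (MOMCl), COCCl
Why: O-alkylation of both phenols (MOM protection) should be clean, and the two MOM ethers later serve as the directing groups for metalation.

Step 2
Reactants: 2 3,5-bis(methoxymethoxy)benzaldehyde
Product: 3 1-(dimethoxymethyl)-3,5-bis(methoxymethoxy)benzene
Conditions: HC(OMe)3, MeOH, PPTS (cat.), rt; Et3N quench
Reagents that add atoms: trimethyl orthoformate, COC(OC)OC; methanol, CO
Why: Acid-catalysed acetalisation with the orthoformate as water scavenger masks the aldehyde against n-BuLi, and the mild anhydrous acid should leave the aryl MOM ethers intact.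

Step 3
Reactants: 3 1-(dimethoxymethyl)-3,5-bis(methoxymethoxy)benzene; 4 1-bromo-3-methylbut-2-ene (prenyl bromide)
Product: 7 3,5-bis(methoxymethoxy)-4-(3-methylbut-2-en-1-yl)benzaldehyde, via aryllithium 5 (not isolated), via prenylated dimethyl acetal 6 (not isolated)
Conditions: n-BuLi (1.3 equiv), THF, 0 °C; CuI (10 mol%), then 4, −40 °C → rt; then 1 M HCl, THF, 0 °C, short
Reagents that add atoms: water, O
Why: Directed ortho-metalation, in which the two MOM ethers cooperatively direct lithiation to the carbon between them, followed by copper-catalysed SN2 alkylation with prenyl bromide and brief aqueous acid that should hydrolyse only the dimethyl acetal.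

Step 4
Reactants: 7 3,5-bis(methoxymethoxy)-4-(3-methylbut-2-en-1-yl)benzaldehyde; 8 diethyl benzylphosphonate
Product: 9 1,3-bis(methoxymethoxy)-2-(3-methylbut-2-en-1-yl)-5-[(E)-2-phenylethenyl]benzene
Conditions: NaH, THF, 0 °C → rt
Reagents that add atoms: none
Why: Horner–Wadsworth–Emmons olefination of an aromatic aldehyde with a benzylphosphonate carbanion should give the (E)-stilbene selectively.

Step 5
Reactants: 9 1,3-bis(methoxymethoxy)-2-(3-methylbut-2-en-1-yl)-5-[(E)-2-phenylethenyl]benzene
Product: 10 2-(3-methylbut-2-en-1-yl)-5-[(E)-2-phenylethenyl]benzene-1,3-diol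
Conditions: conc. HCl (cat.), MeOH, rt → 40 °C, monitored
Reagents that add atoms: none
Why: Acid-catalysed acetal exchange with methanol removes both MOM groups under conditions that are precedented for phenols carrying an ortho prenyl group.

Step 6
Reactants: 10 2-(3-methylbut-2-en-1-yl)-5-[(E)-2-phenylethenyl]benzene-1,3-diol; 11 3-chloro-3-methylbut-1-yne
Product: 12 3-[(2-methylbut-3-yn-2-yl)oxy]-2-(3-methylbut-2-en-1-yl)-5-[(E)-2-phenylethenyl]phenol
Conditions: 11 (1.0 equiv), DBU (1.2 equiv), CuCl2·2H2O (1 mol%), MeCN, 0 °C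
Reagents that add atoms: none
Why: Copper-catalysed propargylic substitution (copper acetylide, then allenylidene-type electrophile) should form the tertiary aryl propargyl ether; because the two hydroxyl groups are equivalent, limiting chloride gives one mono-ether, separable from recovered diol and bis-ether.

Step 7
Reactants: 12 3-[(2-methylbut-3-yn-2-yl)oxy]-2-(3-methylbut-2-en-1-yl)-5-[(E)-2-phenylethenyl]phenol
Product: 13 tert-butyldimethyl{3-[(2-methylbut-3-yn-2-yl)oxy]-2-(3-methylbut-2-en-1-yl)-5-[(E)-2-phenylethenyl]phenoxy}silane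
Conditions: TBSCl, imidazole, DMF, rt
Reagents that add atoms: tert-butyldimethylsilyl chloride (TBSCl), CC(C)(C)[Si](C)(C)Cl
Why: Silylation of the remaining phenol should prevent its addition to the neighbouring prenyl group or to the carbene in the next step, while the silyloxy group keeps the ring electron-rich para to the reacting carbon.

Step 8
Reactants: 13 tert-butyldimethyl{3-[(2-methylbut-3-yn-2-yl)oxy]-2-(3-methylbut-2-en-1-yl)-5-[(E)-2-phenylethenyl]phenoxy}silane
Product: 15 7-[(tert-butyldimethylsilyl)oxy]-2,2-dimethyl-8-(3-methylbut-2-en-1-yl)-5-[(E)-2-phenylethenyl]chroman-3-one, via alpha-oxo gold carbene 14 (not isolated)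
Conditions: (Me4tBuXPhos)AuNTf2 (5 mol%), 2,6-dichloropyridine N-oxide (1.3 equiv, slow addition), ClCH2CH2Cl, rt
Reagents that add atoms: 2,6-dichloropyridine N-oxide, [O-][n+]1c(Cl)cccc1Cl
Why: The cationic monovalent gold complex activates the terminal alkyne, the N-oxide oxygen adds to the internal alkyne carbon and loss of 2,6-dichloropyridine gives the alpha-oxo gold carbene 14, in which the future C4 is electrophilic although it is the alpha-carbon of the new C3 ketone. The electron-rich arene carbon C4a (ortho to O1, para to the silyloxy group) attacks this carbene in a Friedel–Crafts-type substitution, and rearomatisation with protodeauration should release chroman-3-one 15 and the catalyst. The closest known reaction type is the gold-catalysed oxidative cyclisation of aryl propargyl ethers to chroman-3-ones, the diazo-free counterpart of the intramolecular arylation of aryloxy diazoketones. The pyran ring closes by attack of the tethered arene on the carbene carbon in a six-membered mode (6-exo with respect to the C=Au bond), helped by the Thorpe–Ingold effect of the C2 gem-dimethyl group. No stereocentre is formed. The step needs site selectivity (C4a is the only free ortho carbon because C8 carries the prenyl group), chemoselectivity over the prenyl and stilbene alkenes (arylation through a six-membered transition state should outrun cyclopropanation through rings of eight or more atoms, and the N-oxide does not epoxidise alkenes), and suppression of non-oxidative hydroarylation and of double oxidation (bulky biaryl phosphine, slow addition of the oxidant, no acid additive).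

Step 9
Reactants: 15 7-[(tert-butyldimethylsilyl)oxy]-2,2-dimethyl-8-(3-methylbut-2-en-1-yl)-5-[(E)-2-phenylethenyl]chroman-3-one
Product: 16 (3R)-7-[(tert-butyldimethylsilyl)oxy]-2,2-dimethyl-8-(3-methylbut-2-en-1-yl)-5-[(E)-2-phenylethenyl]chroman-3-ol
Conditions: (S)-Me-CBS oxazaborolidine (0.3 equiv), catecholborane (2 equiv), toluene, −78 → −40 °C; pH 7 aqueous work-up
Reagents that add atoms: none
Why: In the Corey–Bakshi–Shibata reduction the ketone should bind the catalyst boron on the side of the smaller C4 methylene, with the quaternary C2 as the large group, so the (S)-catalyst delivers hydride to the face that gives the (R)-carbinol; catecholborane should not hydroborate the alkenes at this temperature.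

Step 10
Reactants: 16 (3R)-7-[(tert-butyldimethylsilyl)oxy]-2,2-dimethyl-8-(3-methylbut-2-en-1-yl)-5-[(E)-2-phenylethenyl]chroman-3-ol
Product: 17 (3R)-2,2-dimethyl-8-(3-methylbut-2-en-1-yl)-5-[(E)-2-phenylethenyl]chromane-3,7-diol
Conditions: TBAF, AcOH (1:1), THF, 0 °C
Reagents that add atoms: none
Why: Fluoride-mediated cleavage of the aryl silyl ether under acetic acid buffering should free the phenol without touching the prenyl group, the stilbene or the C3 stereocentre.

**Compound list**
1 | 3,5-dihydroxybenzaldehyde | O=Cc1cc(O)cc(O)c1 | starting material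
2 | 3,5-bis(methoxymethoxy)benzaldehyde | COCOc1cc(C=O)cc(OCOC)c1 | intermediate
3 | 1-(dimethoxymethyl)-3,5-bis(methoxymethoxy)benzene | COCOc1cc(C(OC)OC)cc(OCOC)c1 | intermediate
4 | 1-bromo-3-methylbut-2-ene (prenyl bromide) | CC(C)=CCBr | starting material
5 | [4-(dimethoxymethyl)-2,6-bis(methoxymethoxy)phenyl]lithium | [Li]c1c(OCOC)cc(C(OC)OC)cc1OCOC | intermediate
6 | 5-(dimethoxymethyl)-1,3-bis(methoxymethoxy)-2-(3-methylbut-2-en-1-yl)benzene | COCOc1cc(C(OC)OC)cc(OCOC)c1CC=C(C)C | intermediate
7 | 3,5-bis(methoxymethoxy)-4-(3-methylbut-2-en-1-yl)benzaldehyde | COCOc1cc(C=O)cc(OCOC)c1CC=C(C)C | intermediate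
8 | diethyl benzylphosphonate | CCOP(=O)(Cc1ccccc1)OCC | starting material
9 | 1,3-bis(methoxymethoxy)-2-(3-methylbut-2-en-1-yl)-5-[(E)-2-phenylethenyl]benzene | COCOc1cc(/C=C/c2ccccc2)cc(OCOC)c1CC=C(C)C | intermediate
10 | 2-(3-methylbut-2-en-1-yl)-5-[(E)-2-phenylethenyl]benzene-1,3-diol | Oc1cc(/C=C/c2ccccc2)cc(O)c1CC=C(C)C | intermediate
11 | 3-chloro-3-methylbut-1-yne | CC(C)(Cl)C#C | starting material
12 | 3-[(2-methylbut-3-yn-2-yl)oxy]-2-(3-methylbut-2-en-1-yl)-5-[(E)-2-phenylethenyl]phenol | CC(C)=CCc1c(O)cc(/C=C/c2ccccc2)cc1OC(C)(C)C#C | intermediate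
13 | tert-butyldimethyl{3-[(2-methylbut-3-yn-2-yl)oxy]-2-(3-methylbut-2-en-1-yl)-5-[(E)-2-phenylethenyl]phenoxy}silane | CC(C)=CCc1c(O[Si](C)(C)C(C)(C)C)cc(/C=C/c2ccccc2)cc1OC(C)(C)C#C | intermediate
14 | alpha-oxo gold carbene from 13 (Me4tBuXPhos on gold, NTf2 counter-ion) | CC(C)=CCc1c(O[Si](C)(C)C(C)(C)C)cc(/C=C/c2ccccc2)cc1OC(C)(C)C(=O)C=[Au][P+](C(C)(C)C)(C(C)(C)C)c1c(C)c(C)c(C)c(C)c1-c1c(C(C)C)cc(C(C)C)cc1C(C)C.[N-](S(=O)(=O)C(F)(F)F)S(=O)(=O)C(F)(F)F | intermediate
15 | 7-[(tert-butyldimethylsilyl)oxy]-2,2-dimethyl-8-(3-methylbut-2-en-1-yl)-5-[(E)-2-phenylethenyl]chroman-3-one | CC(C)=CCc1c(O[Si](C)(C)C(C)(C)C)cc(/C=C/c2ccccc2)c2c1OC(C)(C)C(=O)C2 | intermediate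
16 | (3R)-7-[(tert-butyldimethylsilyl)oxy]-2,2-dimethyl-8-(3-methylbut-2-en-1-yl)-5-[(E)-2-phenylethenyl]chroman-3-ol | CC(C)=CCc1c(O[Si](C)(C)C(C)(C)C)cc(/C=C/c2ccccc2)c2c1OC(C)(C)[C@H](O)C2 | intermediate
17 | (3R)-2,2-dimethyl-8-(3-methylbut-2-en-1-yl)-5-[(E)-2-phenylethenyl]chromane-3,7-diol | CC(C)=CCc1c(O)cc(/C=C/c2ccccc2)c2c1OC(C)(C)[C@H](O)C2 | target

**Summary**
Total step count: 10. Longest linear sequence: 10 steps (fully linear from 1).

Steps most likely to fail:

Step 8. The gold carbene may be diverted: non-oxidative cycloisomerisation of the propargyl ether, a second oxidation of the carbene, or capture of the carbene by one of the alkenes. Fallback: starting from 13, heating in N,N-diethylaniline at about 190 °C should give, by propargyl Claisen rearrangement, 1,5-hydrogen shift and oxa-6π electrocyclisation, the 2H-chromene F1. Jacobsen epoxidation of the chromene double bond with (R,R)-N,N'-bis(3,5-di-tert-butylsalicylidene)-1,2-cyclohexanediaminomanganese chloride (trivalent manganese), NaOCl and 4-phenylpyridine N-oxide in CH2Cl2 at 0 °C should give the (3R,4R)-epoxide F2. This is reduced at once with LiAlH4 in THF at 0 °C at the benzylic C4, and the sequence comes back to the route at 16, replacing steps 8 and 9.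

Step 9. Facial discrimination by the oxazaborolidine may be poor because both flanks of the ketone are ring carbons, and enolisation towards C4 may compete. Fallback: starting from 15, NaBH4 in MeOH at 0 °C should give the racemic chromanol F3. Kinetic resolution with immobilised Candida antarctica lipase B and vinyl acetate in MTBE at 40 °C is expected, by the usual size rule for secondary alcohols, to acylate the (R)-enantiomer to the (R)-acetate F4 and leave the (S)-chromanol F5. After separation, K2CO3 in MeOH should cleave both the acetate and the aryl silyl ether of F4, so the sequence comes back to the route at 17. F5 is returned to 15 by Dess–Martin oxidation.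

Step 6. O-alkylation at the phenol flanked by the prenyl group may be sluggish, or may run on to the bis-ether or to C-alkylation. Fallback: starting from 10, alkylation with ethyl 2-bromo-2-methylpropanoate (1 equiv) and Cs2CO3 in DMF at 50 °C should give the aryloxy ester F6. Reduction with i-Bu2AlH (2.2 equiv) in CH2Cl2 at −78 °C should give the non-enolisable aryloxy aldehyde F7. Homologation with the Ohira–Bestmann reagent, K2CO3 and MeOH at rt then forms the terminal alkyne, and the sequence comes back to the route at 12.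

**Further compounds**
F1 | step 8 | tert-butyl{[2,2-dimethyl-8-(3-methylbut-2-en-1-yl)-5-[(E)-2-phenylethenyl]-2H-chromen-7-yl]oxy}dimethylsilane | CC(C)=CCc1c(O[Si](C)(C)C(C)(C)C)cc(/C=C/c2ccccc2)c2c1OC(C)(C)C=C2
F2 | step 8 | (3R,4R)-7-[(tert-butyldimethylsilyl)oxy]-3,4-epoxy-2,2-dimethyl-8-(3-methylbut-2-en-1-yl)-5-[(E)-2-phenylethenyl]chromane | CC(C)=CCc1c(O[Si](C)(C)C(C)(C)C)cc(/C=C/c2ccccc2)c2c1OC(C)(C)[C@@H]1O[C@@H]12
F3 | step 9 | racemic 7-[(tert-butyldimethylsilyl)oxy]-2,2-dimethyl-8-(3-methylbut-2-en-1-yl)-5-[(E)-2-phenylethenyl]chroman-3-ol | CC(C)=CCc1c(O[Si](C)(C)C(C)(C)C)cc(/C=C/c2ccccc2)c2c1OC(C)(C)C(O)C2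
F4 | step 9 | (3R)-7-[(tert-butyldimethylsilyl)oxy]-2,2-dimethyl-8-(3-methylbut-2-en-1-yl)-5-[(E)-2-phenylethenyl]chroman-3-yl acetate | CC(C)=CCc1c(O[Si](C)(C)C(C)(C)C)cc(/C=C/c2ccccc2)c2c1OC(C)(C)[C@H](OC(C)=O)C2
F5 | step 9 | (3S)-7-[(tert-butyldimethylsilyl)oxy]-2,2-dimethyl-8-(3-methylbut-2-en-1-yl)-5-[(E)-2-phenylethenyl]chroman-3-ol | CC(C)=CCc1c(O[Si](C)(C)C(C)(C)C)cc(/C=C/c2ccccc2)c2c1OC(C)(C)[C@@H](O)C2
F6 | step 6 | ethyl 2-{3-hydroxy-2-(3-methylbut-2-en-1-yl)-5-[(E)-2-phenylethenyl]phenoxy}-2-methylpropanoate | CCOC(=O)C(C)(C)Oc1cc(/C=C/c2ccccc2)cc(O)c1CC=C(C)C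
F7 | step 6 | 2-{3-hydroxy-2-(3-methylbut-2-en-1-yl)-5-[(E)-2-phenylethenyl]phenoxy}-2-methylpropanal | O=CC(C)(C)Oc1cc(/C=C/c2ccccc2)cc(O)c1CC=C(C)C
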